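## Structural features

The target consists of two 2,3-diaryl-2,3-dihydrobenzofurans. The first (O1, C2, C3, benzo ring A = C3a–C7a) carries the formyl group at C5, para to O1, and a 4-hydroxyphenyl group (ring B) at C2. The second (O1', C2', C3', resorcinol ring C = C3a'–C7a') carries a free hydroxyl at C6', a 3,5-dihydroxyphenyl group (ring D) at C3' and a 4-hydroxyphenyl group (ring E) at C2'. The two units are joined by the single bond C3–C4', so ring C is 1,2,3,5-tetrasubstituted, with C4', C3a' and C7a' on three contiguous positions. There are four stereocentres in two vicinal pairs, C2/C3 and C2'/C3', each trans and all R; C3 and C3' face each other across the C4'–C3a' edge. C3 and C3' are diarylmethine carbons that cannot be corrected once set, whereas the C2–O1 and C2'–O1' bonds ionise under acid and reclose, so trans is reachable from cis. Fragile elements are the five phenols, the aldehyde, these acid-labile benzylic C–O bonds, and ring D, which could trap a cation at C2 in a seven-membered Friedel–Crafts closure. The real difficulty is absolute control at C3 and C3' together with the congestion at C3a'. The key step uses the fact that C3 is a diarylmethine between ring A and ring C and C2 is a benzylic carbon on O1, so C3 can be a diaryl carbene that inserts into a C–H bond of an O–CH2–aryl ether on ring A.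

## Logic of the disconnections

20 to 19. No skeletal bond is cut. The five phenols are capped (four methyl ethers, one benzylic ether at O6'), the formyl group becomes an acetal, and C2 and C2' are relaxed from trans to cis. Carbene insertion delivers cis rings, and a Lewis acid opens and recloses the C2–O1 and C2'–O1' bonds to the more stable trans rings, so ether cleavage and epimerisation share one step. The demand is that six protecting groups fall without Friedel–Crafts damage and that C3 and C3' stay untouched.

19 to 17 (through 18). The bond C2'–C3' is cut. C3' is a diarylmethine between rings C and D and C2' sits on O1', so C3' becomes a carbene and C2' the CH2 of the benzylic ether at O7a'. This removes one ring and two stereocentres and reuses the catalyst of the key step. The carbene is flanked by two ortho substituents and the catalyst must set C3' against existing centres. The only other activated C–H bond nearby, C2–H, must point away, which is why the first ring is kept cis at this stage.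

17 to 13 and 14 (through 15 and 16). The bond C3a'–C3' is cut and the hydrazone C=N is traced back to a nitrile. Ring D and C3' arrive as one commercial piece, and exchange at an imine avoids condensing a ketone that sits between two ortho substituents. The demand is halogen–metal exchange at the most hindered position of ring C and addition of the anion before proton transfer from C3–H or the neighbouring O–CH2 group intervenes.

13 to 12. The bond C2–C3 is cut, which opens the formyl-ring dihydrofuran. The retron is a diaryl carbene at C3 beside an aryl benzyl ether on ring A. One ring and both stereocentres vanish and an achiral, acyclic compound remains. The forward step needs enantiocontrol at C3 from the catalyst alone, preference for the one C–H bond in 1,5-relation, and tolerance of the bromine, the acetal and two further benzylic ethers. Ring C is carried as a bis(benzylic ether), so the ether for the second insertion is already in place at O7a' and no late selective dealkylation next to acid-labile rings is needed.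

12 to 11 to 10 to 9. No skeletal bond is cut; the diazo carbon is traced through hydrazone and ketone to a carbinol. The carbinol is the product of a simple addition. The demand is condensation on a ketone with one ortho substituent on each ring under basic conditions that keep the acetal.

9 to 7 and 4 (through 8). The bond C3–C3a is cut. The ring A halogen becomes the nucleophile and the ring C aldehyde the electrophile, which leaves the ring C bromine untouched. Two benzene building blocks of similar size result. The addition to the aldehyde must outrun exchange with the bromine of 4.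

7 to 6 to 5 and 3. The O1–CH2 ether bond and the acetal are removed. The benzyl group is not a protecting group: its CH2 becomes C2 and its ring becomes ring B. The acetalisation must be mild enough for the benzylic ether.

4 to 2 and 3; 2 to 1. The two O–CH2 bonds on ring C are cut and the methyl groups of 1 are exchanged. 1 fixes the bromine position; one new ether becomes C2' and ring E, the other is a protecting group that falls in the last step. Two early steps on cheap material replace a late chelation-controlled dealkylation.

## Other disconnections considered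

Alternative 1: The cut runs through the two exocyclic bonds on adjacent positions of ring C, C3–C4' and C3'–C3a'. Forward, a fluoride source releases the aryne from silyl triflate A2, and the enolate carbon of β-keto ester A3 adds at the aryne carbon remote from the flanking methoxy group. The aryl anion closes onto the ketone and the four-membered alkoxide fragments to keto ester A1. In A1 the acetate CH2 is the future C3, the ester carbon the future C2 and the aroyl carbon the future C3'.
- In favour: both congested C–C bonds at C4' and C3a' form in one mild step with regiochemistry fixed by the methoxy group, and no organometallic is forced between two substituents.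
- Against: A1 has no stereocentre and no heterocycle. C3 is an enolisable methylene that must still receive ring A and become a fixed diarylmethine. Both ring C oxygens are methyl ethers, and each dihydrofuran needs its own closure and its own source of absolute configuration.
- Comparison: structurally the aryne step spends its power on the ring C substitution pattern, which the chosen plan buys in 1. Mechanistically it is a polar C–C insertion that creates no chirality, whereas step 9 creates a ring and two stereocentres. The path from A1 to a compound comparable with 13 is expected to be longer than steps 5–9.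
- Better or equal: the C3'–C3a' bond is made intramolecularly by acyl transfer, which is more reliable than the addition of hindered aryllithium 15 in step 10. On regiocontrol of ring C the two plans are equal.

Alternative 2: Ring C itself is cut at C4'–C5' and C3a'–C7a'. Forward, ynone A5, which already contains the trans formyl-ring dihydrobenzofuran with bromine at C5 as latent formyl group, undergoes Diels–Alder addition with diene A6. The nucleophilic diene terminus bonds to the β-carbon of the ynone; loss of an alcohol molecule and of the silyl group aromatises the adduct to phenol A4.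
- In favour: the crowded 1,2,3-pattern of ring C arises by cycloaddition, not by substitution on a hindered arene, and the C3–C4' bond exists before ring C. C2 and C3 are set before the most hindered region is assembled.
- Against: A5 needs an enantiopure trans-2-aryl-3-alkynyl dihydrobenzofuran, for which the insertion of step 9 is not available (the carbene would be alkynyl aryl). C3–H in A5 is benzylic, propargylic and γ to a carbonyl, so isomerisation to an allenyl ketone threatens C3 under thermal conditions. A ketone is present when the bromine is later exchanged for formyl, and the second dihydrofuran is still missing after A4.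
- Comparison: mechanistically it is a thermal pericyclic step without stereochemical consequence, against a catalyst-controlled insertion. On step economy it builds ring C from acyclic material where the chosen plan uses a commercial arene; the route to A5 alone is expected to match steps 1–9.
- Better or equal: the two ring C oxygens emerge differentiated (free OH at C6', methyl ether at C7a' next to the ketone), which the chosen plan buys with steps 1 and 2. Handling of ring A and C3 is equal.

Alternative 3: The second dihydrofuran is cut at C2'–C3' and O1'–C2'. Forward, a carbonate base eliminates sulfinate from phenol sulfone A8 to give an ortho-quinone methide and converts a chiral 4-methoxybenzylsulfonium salt such as A9 into its ylide. The ylide carbon adds to the exocyclic carbon (C3') and the phenoxide displaces the sulfide at C2', giving A7 with bromine at C4'.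
- In favour: two bonds and both stereocentres of the resorcinol-ring dihydrofuran form in one mild basic step, and the chiral sulfide is recoverable.
- Against: A8 has the sulfonyl-bearing carbon between the hydroxyl and the bromine, the most hindered ortho position, so its preparation needs a directed route. Enantiocontrol by a semistabilised benzyl ylide rests on ylide conformation and irreversible betaine formation and is less secure than a dirhodium pocket. After A7 the formyl-ring dihydrofuran must still be built at C4' next to an existing stereocentre, most plausibly by the very insertion of step 9, so this alternative reorders the chosen plan and does not replace its key step.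
- Comparison: mechanistically it is ionic and base-mediated, against a carbene insertion that gives cis and relies on a final equilibration. Step economy is roughly equal; the separate chiral reagent and the synthesis of A8 cost about what the chosen plan spends on 17, and the chosen plan uses one catalyst for both rings.
- Better or equal: the trans ring forms directly, so no acid epimerisation at C2' is needed. It also begins at the crowded ring C and ends at the unhindered ring A, a better order than step 11, where the carbene is flanked on both sides.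

Key step: step 9

Assumption: Rh2(R-PTAD)4, the dirhodium tetrakis[(R)-(1-adamantyl)(phthalimido)acetate], is taken to be the catalyst enantiomer that gives the C3 and C3' configurations drawn, by extrapolation from simpler aryl benzyl ethers; should the sense be opposite, Rh2(S-PTAD)4 is the same reagent in the other hand.

## Route

Step 1
Reactants: 1 2-bromo-3,5-dimethoxybenzaldehyde
Product: 2 2-bromo-3,5-dihydroxybenzaldehyde
Conditions: BBr3 (3 equiv), CH2Cl2, −78 °C → rt; H2O
Reagents that add atoms: none
Why: Lewis acid-mediated O-demethylation of both aryl methyl ethers; the aldehyde is recovered on aqueous work-up and the aryl bromide is inert. This frees both ring C oxygens for benzylic ethers.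

Step 2
Reactants: 2 2-bromo-3,5-dihydroxybenzaldehyde; 3 4-methoxybenzyl chloride (2.2 equiv)
Product: 4 2-bromo-3,5-bis[(4-methoxybenzyl)oxy]benzaldehyde
Conditions: K2CO3, DMF, 60 °C
Reagents that add atoms: none
Why: Williamson ether synthesis on both phenoxides with a reactive benzylic chloride. The ether at C3 of this ring later supplies C2' and ring E; the ether at C5 is a protecting group.

Step 3
Reactants: 5 3-bromo-4-hydroxybenzaldehyde; 3 4-methoxybenzyl chloride
Product: 6 3-bromo-4-[(4-methoxybenzyl)oxy]benzaldehyde
Conditions: K2CO3, DMF, 60 °C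
Reagents that add atoms: none
Why: Williamson ether synthesis on an acidic para-formyl phenol. The benzylic CH2 introduced here becomes C2 and its ring becomes ring B.

Step 4
Reactants: 6 3-bromo-4-[(4-methoxybenzyl)oxy]benzaldehyde
Product: 7 2-{3-bromo-4-[(4-methoxybenzyl)oxy]phenyl}-1,3-dioxolane
Conditions: ethylene glycol, pyridinium p-toluenesulfonate (cat.), toluene, reflux, Dean–Stark
Reagents that add atoms: ethylene glycol, OCCO
Why: Acetalisation with azeotropic removal of water; the weak pyridinium acid spares the benzylic aryl ether. The dioxolane protects the formyl group against organolithiums and hydrazine.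

Step 5
Reactants: 7 2-{3-bromo-4-[(4-methoxybenzyl)oxy]phenyl}-1,3-dioxolane; 4 2-bromo-3,5-bis[(4-methoxybenzyl)oxy]benzaldehyde
Product: 9 {2-bromo-3,5-bis[(4-methoxybenzyl)oxy]phenyl}{5-(1,3-dioxolan-2-yl)-2-[(4-methoxybenzyl)oxy]phenyl}methanol (racemic), via aryllithium 8 (not isolated)
Conditions: n-BuLi, THF, −78 °C; then 4, −78 → −40 °C; H2O
Reagents that add atoms: none
Why: Bromine–lithium exchange followed by 1,2-addition of the aryllithium to the aldehyde, which is much faster than exchange with the aryl bromide of 4. The carbinol centre forms as a racemate and is removed in step 6.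

Step 6
Reactants: 9 the diaryl carbinol
Product: 10 {2-bromo-3,5-bis[(4-methoxybenzyl)oxy]phenyl}{5-(1,3-dioxolan-2-yl)-2-[(4-methoxybenzyl)oxy]phenyl}methanone
Conditions: Dess–Martin periodinane, pyridine, CH2Cl2, 0 °C → rt
Reagents that add atoms: none
Why: Dess–Martin oxidation of a hindered benzhydrol to the benzophenone; pyridine buffers the acetic acid so the acetal survives.

Step 7
Reactants: 10 the diaryl ketone
Product: 11 [{2-bromo-3,5-bis[(4-methoxybenzyl)oxy]phenyl}{5-(1,3-dioxolan-2-yl)-2-[(4-methoxybenzyl)oxy]phenyl}methylidene]hydrazine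
Conditions: N2H4·H2O (20 equiv), n-BuOH, 110 °C
Reagents that add atoms: hydrazine (as hydrate), NN
Why: Hydrazone condensation driven by excess hydrazine and heat. The basic medium keeps acetal and ethers, and the electron-rich aryl bromide is not open to nucleophilic aromatic substitution.

Step 8
Reactants: 11 the hydrazone
Product: 12 {2-bromo-3,5-bis[(4-methoxybenzyl)oxy]phenyl}{5-(1,3-dioxolan-2-yl)-2-[(4-methoxybenzyl)oxy]phenyl}diazomethane
Conditions: MnO2 (activated, 10 equiv), CH2Cl2, rt, dark; filtration through Celite
Reagents that add atoms: none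
Why: Dehydrogenation of an N-unsubstituted hydrazone to the diaryldiazomethane. Diaryl diazo compounds are stable enough to be filtered and used as a solution, which allows slow addition in step 9.

Step 9
Reactants: 12 the diaryldiazomethane
Product: 13 (2S,3S)-3-{2-bromo-3,5-bis[(4-methoxybenzyl)oxy]phenyl}-5-(1,3-dioxolan-2-yl)-2-(4-methoxyphenyl)-2,3-dihydrobenzofuran (cis)
Conditions: Rh2(R-PTAD)4 (1 mol %), CH2Cl2, 0 °C → rt, slow addition of 12
Reagents that add atoms: none
Why: Rh2(R-PTAD)4 attacks the diazo carbon of 12 and N2 leaves, giving a dirhodium-bound diaryl (donor–donor) carbene at C3. One hydrogen of the O–CH2–aryl group ortho to the carbene on ring A, made hydridic by O1 and the 4-methoxyphenyl ring, is transferred to the carbene carbon through a five-membered arrangement (C3, C3a, C7a, O1, C2) while the C2–C3 bond forms in the same asynchronous event. The closest known reaction type is the enantioselective intramolecular C–H insertion of donor–donor dirhodium carbenes, made from diaryl ketone hydrazones, into benzylic ether C–H bonds to give cis-2,3-diaryl-2,3-dihydrobenzofurans. The dihydrofuran ring closes by 1,5-C–H insertion, that is by C–C bond formation between the carbene carbon and the ether carbon with O1 already in the tether. C3 is controlled by the chiral carboxylate ligands, whose phthalimido and adamantyl groups leave one face of the prochiral carbene open to the C–H bond; C2 is set relative to C3 in the same event, the compact transition state placing ring B and ring C cis (the C3 descriptor is S only because bromine raises the rank of ring C; the spatial arrangement is that of C3 in the target). The step needs chemoselectivity for this C–H bond over the two benzylic ether CH2 groups of ring C, the acetal C–H, the aryl bromide and carbene–diazo coupling: the ring C ethers and the acetal are meta to the carbon bearing the carbene and cannot reach it, a donor–donor carbene is too weakly electrophilic to engage bromine or ether oxygen, and slow addition keeps the diazo concentration low. Later equilibration at C2 leaves C3 as set here.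

Step 10
Reactants: 13 the cis bromide; 14 3,5-dimethoxybenzonitrile
Product: 17 [(3,5-dimethoxyphenyl){2-[(2S,3R)-5-(1,3-dioxolan-2-yl)-2-(4-methoxyphenyl)-2,3-dihydrobenzofuran-3-yl]-4,6-bis[(4-methoxybenzyl)oxy]phenyl}methylidene]hydrazine, via aryllithium 15 (not isolated), via ketimine 16 (not isolated)
Conditions: t-BuLi (2.1 equiv), THF, −78 °C; 14, −78 → −20 °C; MeOH; then N2H4·H2O, AcOH (cat.), EtOH, 70 °C
Reagents that add atoms: hydrazine (as hydrate), NN
Why: Bromine–lithium exchange, then addition of the aryllithium to the nitrile gives the N-lithio ketimine. After protonation the ketimine exchanges its nitrogen with hydrazine (transimination, loss of ammonia); the iminium is far more electrophilic than the corresponding doubly ortho-substituted ketone. The existing centres are not touched (the C3 descriptor changes to R only because bromine is gone).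

Step 11
Reactants: 17 the second hydrazone
Product: 19 (2S,3R)-4-[(2S,3R)-5-(1,3-dioxolan-2-yl)-2-(4-methoxyphenyl)-2,3-dihydrobenzofuran-3-yl]-3-(3,5-dimethoxyphenyl)-6-[(4-methoxybenzyl)oxy]-2-(4-methoxyphenyl)-2,3-dihydrobenzofuran (cis,cis), via diazo compound 18 (not isolated)
Conditions: MnO2 (activated), CH2Cl2, rt; filtration; then Rh2(R-PTAD)4 (2 mol %), CH2Cl2, 0 °C → rt
Reagents that add atoms: none
Why: Hydrazone dehydrogenation and a second donor–donor dirhodium carbene 1,5-C–H insertion, now into the O–CH2–aryl group at O7a', forming C2'–C3'. The catalyst sets C3' and the ring closes cis as in step 9. Ring C's other ether is para to the carbene-bearing carbon, and the cis first ring turns C2–H away from the carbene, so no second activated C–H bond is in reach.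

Step 12
Reactants: 19 the cis,cis bis(dihydrobenzofuran)
Product: 20 (2R,3R)-3-[(2R,3R)-3-(3,5-dihydroxyphenyl)-6-hydroxy-2-(4-hydroxyphenyl)-2,3-dihydrobenzofuran-4-yl]-2-(4-hydroxyphenyl)-2,3-dihydrobenzofuran-5-carbaldehyde
Conditions: BBr3 (15 equiv), C6HMe5 (3 equiv), CH2Cl2, −78 °C → rt; H2O
Reagents that add atoms: water, O
Why: Global Lewis acid ether cleavage: BBr3 removes the four methyl ethers, the benzylic ether at O6' (its cation is taken up by pentamethylbenzene in a Friedel–Crafts alkylation) and the acetal, which returns the aldehyde on hydrolysis. Under the same conditions the C2–O1 and C2'–O1' bonds open reversibly to 4-oxyphenyl-stabilised benzylic cations and reclose to the more stable trans rings. C3 and C3' are not part of this equilibrium and keep the configuration set in steps 9 and 11.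

## Compound list

1 | 2-bromo-3,5-dimethoxybenzaldehyde | COc1cc(OC)c(Br)c(C=O)c1 | starting material
2 | 2-bromo-3,5-dihydroxybenzaldehyde | O=Cc1cc(O)cc(O)c1Br | intermediate
3 | 4-methoxybenzyl chloride | COc1ccc(CCl)cc1 | starting material
4 | 2-bromo-3,5-bis[(4-methoxybenzyl)oxy]benzaldehyde | O=Cc1cc(OCc2ccc(OC)cc2)cc(OCc2ccc(OC)cc2)c1Br | intermediate
5 | 3-bromo-4-hydroxybenzaldehyde | O=Cc1ccc(O)c(Br)c1 | starting material
6 | 3-bromo-4-[(4-methoxybenzyl)oxy]benzaldehyde | O=Cc1ccc(OCc2ccc(OC)cc2)c(Br)c1 | intermediate
7 | 2-{3-bromo-4-[(4-methoxybenzyl)oxy]phenyl}-1,3-dioxolane | Brc1cc(C2OCCO2)ccc1OCc1ccc(OC)cc1 | intermediate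
8 | {5-(1,3-dioxolan-2-yl)-2-[(4-methoxybenzyl)oxy]phenyl}lithium | [Li]c1cc(C2OCCO2)ccc1OCc1ccc(OC)cc1 | intermediate (not isolated)
9 | {2-bromo-3,5-bis[(4-methoxybenzyl)oxy]phenyl}{5-(1,3-dioxolan-2-yl)-2-[(4-methoxybenzyl)oxy]phenyl}methanol (racemic) | OC(c1cc(C2OCCO2)ccc1OCc1ccc(OC)cc1)c1cc(OCc2ccc(OC)cc2)cc(OCc2ccc(OC)cc2)c1Br | intermediate
10 | {2-bromo-3,5-bis[(4-methoxybenzyl)oxy]phenyl}{5-(1,3-dioxolan-2-yl)-2-[(4-methoxybenzyl)oxy]phenyl}methanone | O=C(c1cc(C2OCCO2)ccc1OCc1ccc(OC)cc1)c1cc(OCc2ccc(OC)cc2)cc(OCc2ccc(OC)cc2)c1Br | intermediate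
11 | hydrazone of 10 | NN=C(c1cc(C2OCCO2)ccc1OCc1ccc(OC)cc1)c1cc(OCc2ccc(OC)cc2)cc(OCc2ccc(OC)cc2)c1Br | intermediate
12 | {2-bromo-3,5-bis[(4-methoxybenzyl)oxy]phenyl}{5-(1,3-dioxolan-2-yl)-2-[(4-methoxybenzyl)oxy]phenyl}diazomethane | [N-]=[N+]=C(c1cc(C2OCCO2)ccc1OCc1ccc(OC)cc1)c1cc(OCc2ccc(OC)cc2)cc(OCc2ccc(OC)cc2)c1Br | intermediate
13 | (2S,3S)-3-{2-bromo-3,5-bis[(4-methoxybenzyl)oxy]phenyl}-5-(1,3-dioxolan-2-yl)-2-(4-methoxyphenyl)-2,3-dihydrobenzofuran (cis) | O1CCOC1c1ccc2c(c1)[C@@H](c1cc(OCc3ccc(OC)cc3)cc(OCc3ccc(OC)cc3)c1Br)[C@@H](c1ccc(OC)cc1)O2 | intermediate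
14 | 3,5-dimethoxybenzonitrile | N#Cc1cc(OC)cc(OC)c1 | starting material
15 | {2-[(2S,3R)-5-(1,3-dioxolan-2-yl)-2-(4-methoxyphenyl)-2,3-dihydrobenzofuran-3-yl]-4,6-bis[(4-methoxybenzyl)oxy]phenyl}lithium | O1CCOC1c1ccc2c(c1)[C@@H](c1cc(OCc3ccc(OC)cc3)cc(OCc3ccc(OC)cc3)c1[Li])[C@@H](c1ccc(OC)cc1)O2 | intermediate (not isolated)
16 | 1-(3,5-dimethoxyphenyl)-1-{2-[(2S,3R)-5-(1,3-dioxolan-2-yl)-2-(4-methoxyphenyl)-2,3-dihydrobenzofuran-3-yl]-4,6-bis[(4-methoxybenzyl)oxy]phenyl}methanimine | O1CCOC1c1ccc2c(c1)[C@@H](c1cc(OCc3ccc(OC)cc3)cc(OCc3ccc(OC)cc3)c1C(=N)c1cc(OC)cc(OC)c1)[C@@H](c1ccc(OC)cc1)O2 | intermediate (not isolated)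
17 | [(3,5-dimethoxyphenyl){2-[(2S,3R)-5-(1,3-dioxolan-2-yl)-2-(4-methoxyphenyl)-2,3-dihydrobenzofuran-3-yl]-4,6-bis[(4-methoxybenzyl)oxy]phenyl}methylidene]hydrazine | O1CCOC1c1ccc2c(c1)[C@@H](c1cc(OCc3ccc(OC)cc3)cc(OCc3ccc(OC)cc3)c1C(=NN)c1cc(OC)cc(OC)c1)[C@@H](c1ccc(OC)cc1)O2 | intermediate
18 | (2S,3R)-3-{2-[diazo(3,5-dimethoxyphenyl)methyl]-3,5-bis[(4-methoxybenzyl)oxy]phenyl}-5-(1,3-dioxolan-2-yl)-2-(4-methoxyphenyl)-2,3-dihydrobenzofuran | O1CCOC1c1ccc2c(c1)[C@@H](c1cc(OCc3ccc(OC)cc3)cc(OCc3ccc(OC)cc3)c1C(=[N+]=[N-])c1cc(OC)cc(OC)c1)[C@@H](c1ccc(OC)cc1)O2 | intermediate (not isolated)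
19 | (2S,3R)-4-[(2S,3R)-5-(1,3-dioxolan-2-yl)-2-(4-methoxyphenyl)-2,3-dihydrobenzofuran-3-yl]-3-(3,5-dimethoxyphenyl)-6-[(4-methoxybenzyl)oxy]-2-(4-methoxyphenyl)-2,3-dihydrobenzofuran (cis,cis) | O1CCOC1c1ccc2c(c1)[C@@H](c1cc(OCc4ccc(OC)cc4)cc3c1[C@@H](c1cc(OC)cc(OC)c1)[C@@H](c1ccc(OC)cc1)O3)[C@@H](c1ccc(OC)cc1)O2 | intermediate
20 | (2R,3R)-3-[(2R,3R)-3-(3,5-dihydroxyphenyl)-6-hydroxy-2-(4-hydroxyphenyl)-2,3-dihydrobenzofuran-4-yl]-2-(4-hydroxyphenyl)-2,3-dihydrobenzofuran-5-carbaldehyde | O=Cc1ccc2c(c1)[C@@H](c1cc(O)cc3c1[C@@H](c1cc(O)cc(O)c1)[C@H](c1ccc(O)cc1)O3)[C@H](c1ccc(O)cc1)O2 | target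

## Step count and least certain steps

Total step count: 12. Longest linear sequence: 10 steps (steps 3–12; the branch through steps 1 and 2 is equally long).

Step 9 (key step). The carbene may couple with unreacted diazo compound to an azine. The ortho bromine twists ring C out of the carbene plane and may erode facial selectivity in the catalyst pocket; it also slows the condensation of step 7. Fallback, from 7 back to 13, with the bromine introduced after ring closure:
- 3,5-Dihydroxybenzaldehyde F1 is alkylated with 3 as in step 2 to 3,5-bis[(4-methoxybenzyl)oxy]benzaldehyde F2.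
- Aryllithium 8 from 7 adds to it to give the bromine-free carbinol F3, which is oxidised to the ketone F4, condensed to the hydrazone F5 and dehydrogenated to the diazo compound F6 under the conditions of steps 6–8.
- Insertion with Rh2(R-PTAD)4 gives the bromine-free cis-dihydrobenzofuran F7; the carbene then carries an unhindered 3,5-dialkoxyphenyl group, the best-precedented case.
- N-Bromosuccinimide at low temperature brominates the symmetric, most electron-rich ring C ortho to the benzylic carbon and returns 13.

Step 10. Addition of the doubly ortho-substituted aryllithium to the nitrile may be slow. During that time proton transfer from the neighbouring O–CH2 group or from C3–H could quench the anion or open the dihydrofuran by β-elimination, and imine–hydrazine exchange at the crowded carbon may stall. Fallback, from 13 back to 17: the aryllithium is trapped at −78 °C with 3,5-dimethoxybenzaldehyde F8, which reacts at once, to give the carbinol F9. Dess–Martin oxidation gives the ketone F10, which is condensed with anhydrous hydrazine in n-butanol in a sealed vessel at 130 °C to give 17.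

Step 11. Catalyst control at C3' may be opposed by the existing C2 and C3 centres (mismatched double stereodifferentiation), and steric shielding of the O–CH2 group may divert the carbene to azine formation. Fallback by anionic ring closure, from 13 to 20:
- 13 is taken through carbinol F9 to ketone F10 as above.
- Lithium 2,2,6,6-tetramethylpiperidide deprotonates the O–CH2 group at O7a'; the carbanion adds to the ketone, and mild dehydration gives the benzofuran F11.
- H2 over Pd/C under pressure adds cis across C2'=C3' and removes the benzylic ether at O6' to give the cis,cis phenol F12. C3' is then substrate-controlled and its epimers must be separated.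
- F12 goes to 20 under the conditions of step 12.

Step 12. A ring-opened C2 cation may be captured by ring D in a seven-membered Friedel–Crafts closure, or elimination to a triarylethylene and reprotonation may scramble C3. The liberated benzylic cation may alkylate the substrate, and demethylation may stay incomplete. Fallback in two stages with a change of demethylation mechanism, from 19 to 20: aqueous trifluoroacetic acid in CH2Cl2 with pentamethylbenzene removes the benzylic ether and the acetal and equilibrates both rings to trans, giving the tetramethyl ether F13. NaSEt in DMF at 130 °C then cleaves the four methyl ethers by nucleophilic attack at methyl, without a Lewis acid.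

## Further compounds

F1 | step 9 | 3,5-dihydroxybenzaldehyde | O=Cc1cc(O)cc(O)c1
F2 | step 9 | 3,5-bis[(4-methoxybenzyl)oxy]benzaldehyde | O=Cc1cc(OCc2ccc(OC)cc2)cc(OCc2ccc(OC)cc2)c1
F3 | step 9 | {3,5-bis[(4-methoxybenzyl)oxy]phenyl}{5-(1,3-dioxolan-2-yl)-2-[(4-methoxybenzyl)oxy]phenyl}methanol (racemic) | OC(c1cc(C2OCCO2)ccc1OCc1ccc(OC)cc1)c1cc(OCc2ccc(OC)cc2)cc(OCc2ccc(OC)cc2)c1
F4 | step 9 | {3,5-bis[(4-methoxybenzyl)oxy]phenyl}{5-(1,3-dioxolan-2-yl)-2-[(4-methoxybenzyl)oxy]phenyl}methanone | O=C(c1cc(C2OCCO2)ccc1OCc1ccc(OC)cc1)c1cc(OCc2ccc(OC)cc2)cc(OCc2ccc(OC)cc2)c1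
F5 | step 9 | hydrazone of F4 | NN=C(c1cc(C2OCCO2)ccc1OCc1ccc(OC)cc1)c1cc(OCc2ccc(OC)cc2)cc(OCc2ccc(OC)cc2)c1
F6 | step 9 | {3,5-bis[(4-methoxybenzyl)oxy]phenyl}{5-(1,3-dioxolan-2-yl)-2-[(4-methoxybenzyl)oxy]phenyl}diazomethane | [N-]=[N+]=C(c1cc(C2OCCO2)ccc1OCc1ccc(OC)cc1)c1cc(OCc2ccc(OC)cc2)cc(OCc2ccc(OC)cc2)c1
F7 | step 9 | (2S,3R)-3-{3,5-bis[(4-methoxybenzyl)oxy]phenyl}-5-(1,3-dioxolan-2-yl)-2-(4-methoxyphenyl)-2,3-dihydrobenzofuran (cis) | O1CCOC1c1ccc2c(c1)[C@@H](c1cc(OCc3ccc(OC)cc3)cc(OCc3ccc(OC)cc3)c1)[C@@H](c1ccc(OC)cc1)O2
F8 | step 10 | 3,5-dimethoxybenzaldehyde | O=Cc1cc(OC)cc(OC)c1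
F9 | step 10 | {2-[(2S,3R)-5-(1,3-dioxolan-2-yl)-2-(4-methoxyphenyl)-2,3-dihydrobenzofuran-3-yl]-4,6-bis[(4-methoxybenzyl)oxy]phenyl}(3,5-dimethoxyphenyl)methanol (carbinol epimers) | O1CCOC1c1ccc2c(c1)[C@@H](c1cc(OCc3ccc(OC)cc3)cc(OCc3ccc(OC)cc3)c1C(O)c1cc(OC)cc(OC)c1)[C@@H](c1ccc(OC)cc1)O2
F10 | step 10 | {2-[(2S,3R)-5-(1,3-dioxolan-2-yl)-2-(4-methoxyphenyl)-2,3-dihydrobenzofuran-3-yl]-4,6-bis[(4-methoxybenzyl)oxy]phenyl}(3,5-dimethoxyphenyl)methanone | O1CCOC1c1ccc2c(c1)[C@@H](c1cc(OCc3ccc(OC)cc3)cc(OCc3ccc(OC)cc3)c1C(=O)c1cc(OC)cc(OC)c1)[C@@H](c1ccc(OC)cc1)O2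
F11 | step 11 | (2S,3R)-3-{3-(3,5-dimethoxyphenyl)-6-[(4-methoxybenzyl)oxy]-2-(4-methoxyphenyl)benzofuran-4-yl}-5-(1,3-dioxolan-2-yl)-2-(4-methoxyphenyl)-2,3-dihydrobenzofuran | O1CCOC1c1ccc2c(c1)[C@@H](c1cc(OCc4ccc(OC)cc4)cc3oc(-c4ccc(OC)cc4)c(-c4cc(OC)cc(OC)c4)c13)[C@@H](c1ccc(OC)cc1)O2
F12 | step 11 | (2S,3R)-4-[(2S,3R)-5-(1,3-dioxolan-2-yl)-2-(4-methoxyphenyl)-2,3-dihydrobenzofuran-3-yl]-3-(3,5-dimethoxyphenyl)-2-(4-methoxyphenyl)-2,3-dihydrobenzofuran-6-ol | O1CCOC1c1ccc2c(c1)[C@@H](c1cc(O)cc3c1[C@@H](c1cc(OC)cc(OC)c1)[C@@H](c1ccc(OC)cc1)O3)[C@@H](c1ccc(OC)cc1)O2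
F13 | step 12 | (2R,3R)-3-[(2R,3R)-3-(3,5-dimethoxyphenyl)-6-hydroxy-2-(4-methoxyphenyl)-2,3-dihydrobenzofuran-4-yl]-2-(4-methoxyphenyl)-2,3-dihydrobenzofuran-5-carbaldehyde | O=Cc1ccc2c(c1)[C@@H](c1cc(O)cc3c1[C@@H](c1cc(OC)cc(OC)c1)[C@H](c1ccc(OC)cc1)O3)[C@H](c1ccc(OC)cc1)O2
A1 | alternative 1 | methyl 2-[2-(3,5-dimethoxybenzoyl)-3,5-dimethoxyphenyl]acetate | COC(=O)Cc1cc(OC)cc(OC)c1C(=O)c1cc(OC)cc(OC)c1
A2 | alternative 1 | 3,5-dimethoxy-2-(trimethylsilyl)phenyl trifluoromethanesulfonate | COc1cc(OC)c([Si](C)(C)C)c(OS(=O)(=O)C(F)(F)F)c1
A3 | alternative 1 | methyl 3-(3,5-dimethoxyphenyl)-3-oxopropanoate | COC(=O)CC(=O)c1cc(OC)cc(OC)c1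
A4 | alternative 2 | {2-[(2R,3R)-5-bromo-2-(4-methoxyphenyl)-2,3-dihydrobenzofuran-3-yl]-4-hydroxy-6-methoxyphenyl}(3,5-dimethoxyphenyl)methanone | Brc1ccc2c(c1)[C@@H](c1cc(O)cc(OC)c1C(=O)c1cc(OC)cc(OC)c1)[C@H](c1ccc(OC)cc1)O2
A5 | alternative 2 | 3-[(2R,3R)-5-bromo-2-(4-methoxyphenyl)-2,3-dihydrobenzofuran-3-yl]-1-(3,5-dimethoxyphenyl)prop-2-yn-1-one | Brc1ccc2c(c1)[C@@H](C#CC(=O)c1cc(OC)cc(OC)c1)[C@H](c1ccc(OC)cc1)O2
A6 | alternative 2 | 1,1-dimethoxy-3-(trimethylsilyloxy)buta-1,3-diene | C=C(O[Si](C)(C)C)C=C(OC)OC
A7 | alternative 3 | (2R,3R)-4-bromo-3-(3,5-dimethoxyphenyl)-6-methoxy-2-(4-methoxyphenyl)-2,3-dihydrobenzofuran | Brc1cc(OC)cc2c1[C@@H](c1cc(OC)cc(OC)c1)[C@H](c1ccc(OC)cc1)O2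
A8 | alternative 3 | 3-bromo-2-[(3,5-dimethoxyphenyl)(4-methylbenzenesulfonyl)methyl]-5-methoxyphenol (racemic) | Oc1cc(OC)cc(Br)c1C(c1cc(OC)cc(OC)c1)S(=O)(=O)c1ccc(C)cc1
A9 | alternative 3 | (2R,5R)-1-(4-methoxybenzyl)-2,5-dimethylthiolan-1-ium tetrafluoroborate | C[C@@H]1CC[C@@H](C)[S+]1Cc1ccc(OC)cc1.F[B-](F)(F)F
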